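## Assumptions
- Moracin Q has no stereocentres, so it is achiral and there is no enantiomer to control.
- 3-Bromo-5-hydroxy-4-methoxybenzaldehyde (5-bromoisovanillin) is assumed to be commercially available.

## Retrosynthesis
- Moracin Q comes from global fluoride removal of three aryl TIPS ethers in the last step.
- The C4 benzyl ketone comes from Pd α-arylation of 3-methylbutan-2-one with 4-bromobenzofuran 13. The C4 bromide is carried in from 5-bromoisovanillin, so C4 is never functionalised late.
- The 2-arylbenzofuran comes from Sonogashira coupling and 5-endo cyclisation of o-iodophenol 12 with 3,5-bis(TIPSO)phenylacetylene (5).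
- Phenol 12 comes from ortho-iodination of phenol 10. Phenol 10 comes from Baeyer–Villiger oxidation of aldehyde 7 and methanolysis of the resulting formate. Aldehyde 7 comes from 5-bromoisovanillin. Alkyne 5 comes from 3,5-dihydroxybenzaldehyde by silylation and Ohira–Bestmann homologation.
- Ring order: the benzene ring, with its OMe, O and Br substituents, comes from the starting material. The furan is closed in step 7 and the side chain is added in step 8.

## Route

**Step 1**
Reactants: 1 (3,5-dihydroxybenzaldehyde), 2 (triisopropylsilyl chloride)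
Product: 3 (3,5-bis(TIPSO)benzaldehyde)
Conditions: TIPSCl (2.3 equiv), imidazole, DMF, rt
Reagents that add atoms: TIPSCl, CC(C)[Si](Cl)(C(C)C)C(C)C
Why: Silylation of the two phenols gives base-stable aryl silyl ethers that fluoride removes at the end without touching the aryl methyl ether. No stereocentre is formed.

**Step 2**
Reactants: 3, 4 (Ohira–Bestmann reagent)
Product: 5 (1-ethynyl-3,5-bis(TIPSO)benzene)
Conditions: 4 (1.5 equiv), K2CO3, MeOH, rt
Reagents that add atoms: dimethyl (1-diazo-2-oxopropyl)phosphonate, COP(=O)(OC)C(=[N+]=[N-])C(C)=O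
Why: The Ohira–Bestmann (Seyferth–Gilbert-type) homologation turns the aldehyde into a terminal alkyne under mild conditions that the hindered aryl TIPS ethers tolerate. No stereocentre is formed.

**Step 3**
Reactants: 6 (3-bromo-5-hydroxy-4-methoxybenzaldehyde), 2 (triisopropylsilyl chloride)
Product: 7 (3-bromo-4-methoxy-5-(TIPSO)benzaldehyde)
Conditions: TIPSCl, imidazole, DMF, rt
Reagents that add atoms: TIPSCl, CC(C)[Si](Cl)(C(C)C)C(C)C
Why: Silylation protects the future C6 oxygen, which must be masked before the oxidation and iodination. The bulky group also hinders the adjacent C–H in the later iodination.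

**Step 4**
Reactants: 7, 8 (mCPBA)
Product: 9 (3-bromo-4-methoxy-5-(TIPSO)phenyl formate)
Conditions: mCPBA (1.5 equiv), NaHCO3, CH2Cl2, 0 °C to rt
Reagents that add atoms: mCPBA, OOC(=O)c1cccc(Cl)c1 (supplies the inserted O)
Why: Baeyer–Villiger oxidation of an aldehyde that carries a para-OMe group favours aryl migration, so the aryl formate forms and the oxygen later becomes O1. No stereocentre is formed.

**Step 5**
Reactants: 9 (aryl formate)
Product: 10 (3-bromo-4-methoxy-5-(TIPSO)phenol)
Conditions: K2CO3 (cat.), MeOH/THF, 0 °C, 30 min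
Reagents that add atoms: none (methanol leaves as methyl formate; only H is added to the product)
Why: Mild methanolysis cleaves the activated aryl formate ester and leaves the aryl TIPS and methyl ethers intact.

**Step 6**
Reactants: 10, 11 (N-iodosuccinimide)
Product: 12 (3-bromo-2-iodo-4-methoxy-5-(TIPSO)phenol)
Conditions: NIS (1.05 equiv), cat. TsOH·H2O, MeCN, 0 °C to rt
Reagents that add atoms: N-iodosuccinimide, O=C1CCC(=O)N1I
Why: Electrophilic iodination occurs ortho to the free OH at the carbon para to OTIPS (future C3a). The very bulky OTIPS disfavours the other ortho carbon (future C7), which sets the regiochemistry. No stereocentre is formed.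

**Step 7**
Reactants: 12, 5
Product: 13 (4-bromo-5-methoxy-6-(TIPSO)-2-[3,5-bis(TIPSO)phenyl]benzofuran)
Conditions: PdCl2(PPh3)2 (5 mol %), CuI (10 mol %), Et3N, DMF, 80 °C
Reagents that add atoms: none (alkyne 5 is the coupling partner and is counted as a reactant)
Why: Sonogashira coupling takes place at the far more reactive C–I bond. In situ 5-endo O-cyclisation of the o-alkynylphenol then forms the furan ring and leaves the C4–Br intact.

**Step 8**
Reactants: 13, 14 (3-methylbutan-2-one)
Product: 15 (4-(3-methyl-2-oxobutyl)-5-methoxy-6-(TIPSO)-2-[3,5-bis(TIPSO)phenyl]benzofuran)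
Conditions: Pd(dba)2 (5 mol %), Q-Phos (10 mol %), NaOtBu, 14 (3 equiv), toluene, 80 °C
Reagents that add atoms: 3-methylbutan-2-one, CC(=O)C(C)C
Why: Pd-catalysed ketone α-arylation (Buchwald–Hartwig type) occurs at the less hindered methyl enolate, giving ArCH2C(=O)iPr. The product has no stereocentre, and the excess ketone limits diarylation.

**Step 9**
Reactants: 15, 16 (TBAF)
Product: 17 (moracin Q)
Conditions: TBAF (4 equiv), AcOH (buffer), THF, 0 °C to rt
Reagents that add atoms: none (fluoride only removes Si)
Why: Si–F bond formation cleaves all three aryl TIPS ethers, and buffering with AcOH protects the enolisable ketone. The aryl methyl ether, ketone and benzofuran are untouched.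

## Compound list
1 | 3,5-dihydroxybenzaldehyde | O=Cc1cc(O)cc(O)c1 | starting material
2 | triisopropylsilyl chloride | CC(C)[Si](Cl)(C(C)C)C(C)C | reagent
3 | 3,5-bis(TIPSO)benzaldehyde | O=Cc1cc(O[Si](C(C)C)(C(C)C)C(C)C)cc(O[Si](C(C)C)(C(C)C)C(C)C)c1 | intermediate
4 | dimethyl (1-diazo-2-oxopropyl)phosphonate | COP(=O)(OC)C(=[N+]=[N-])C(C)=O | reagent
5 | 1-ethynyl-3,5-bis(TIPSO)benzene | C#Cc1cc(O[Si](C(C)C)(C(C)C)C(C)C)cc(O[Si](C(C)C)(C(C)C)C(C)C)c1 | intermediate
6 | 3-bromo-5-hydroxy-4-methoxybenzaldehyde | COc1c(Br)cc(C=O)cc1O | starting material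
7 | 3-bromo-4-methoxy-5-(TIPSO)benzaldehyde | COc1c(Br)cc(C=O)cc1O[Si](C(C)C)(C(C)C)C(C)C | intermediate
8 | mCPBA | OOC(=O)c1cccc(Cl)c1 | reagent
9 | 3-bromo-4-methoxy-5-(TIPSO)phenyl formate | COc1c(Br)cc(OC=O)cc1O[Si](C(C)C)(C(C)C)C(C)C | intermediate
10 | 3-bromo-4-methoxy-5-(TIPSO)phenol | COc1c(Br)cc(O)cc1O[Si](C(C)C)(C(C)C)C(C)C | intermediate
11 | N-iodosuccinimide | O=C1CCC(=O)N1I | reagent
12 | 3-bromo-2-iodo-4-methoxy-5-(TIPSO)phenol | COc1c(Br)c(I)c(O)cc1O[Si](C(C)C)(C(C)C)C(C)C | intermediate
13 | 4-bromo-5-methoxy-6-(TIPSO)-2-[3,5-bis(TIPSO)phenyl]benzofuran | COc1c(O[Si](C(C)C)(C(C)C)C(C)C)cc2oc(-c3cc(O[Si](C(C)C)(C(C)C)C(C)C)cc(O[Si](C(C)C)(C(C)C)C(C)C)c3)cc2c1Br | intermediate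
14 | 3-methylbutan-2-one | CC(=O)C(C)C | reagent
15 | 4-(3-methyl-2-oxobutyl)-5-methoxy-6-(TIPSO)-2-[3,5-bis(TIPSO)phenyl]benzofuran | COc1c(O[Si](C(C)C)(C(C)C)C(C)C)cc2oc(-c3cc(O[Si](C(C)C)(C(C)C)C(C)C)cc(O[Si](C(C)C)(C(C)C)C(C)C)c3)cc2c1CC(=O)C(C)C | intermediate
16 | tetrabutylammonium fluoride | CCCC[N+](CCCC)(CCCC)CCCC.[F-] | reagent
17 | moracin Q | COc1c(O)cc2oc(-c3cc(O)cc(O)c3)cc2c1CC(=O)C(C)C | target

## Totals
- Total steps: 9 (alkyne branch: steps 1–2; main sequence: steps 3–9, with the branch joining at step 7).
- Longest linear sequence: 7 steps, from 6 through steps 3 to 9.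

## Three steps most likely to fail
1. **Step 6, regioselective iodination.** Both ortho sites are flanked (by Br or by OTIPS), so a mixture of C3a and C7 iodides is possible.
   - Fallback: install C4 by a Claisen route instead. Iodinate 3-benzyloxy-4-allyloxyphenol at the carbon para to OBn. Build the 5-allyloxy-6-benzyloxy-2-arylbenzofuran by Sonogashira coupling and cyclisation. A thermal aromatic Claisen rearrangement can then only reach C4.
   - Convert the C4 allyl group to prenyl by cross-metathesis with 2-methylbut-2-ene. Epoxidise, then run a Meinwald hydride-shift rearrangement to give ArCH2C(=O)iPr. Finally methylate O5 and remove the benzyl and aryl protecting groups.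
2. **Step 8, α-arylation.** The aryl bromide is electron-rich and hindered by the flanking OMe and the peri furan C3–H. Diarylation, or attack at the methine, is possible.
   - Fallback: build the ketone stepwise. Negishi coupling of 13 with BrZnCH2CO2Et gives the aryl acetate. Saponify, convert to the Weinreb amide, and add iPrMgCl.
3. **Step 7, Sonogashira/cyclisation.** The iodide is flanked by Br and OH, so coupling may be slow and the alkynylphenol may not cyclise. Glaser homocoupling of the alkyne is a competing side reaction.
   - Fallback: use a Pd-free Castro–Stephens coupling. Heat 12 with the preformed copper(I) acetylide of 5 in refluxing pyridine, which couples and cyclises.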